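## Analysis of the target

Numbering used throughout: ring C is the dioxane ring O1–C2–C3–O4–C4a–C8a; ring B is the benzo ring C4a–C5–C6–C7–C8–C8a; ring A is the 3,4,5-trimethoxyphenyl group on C2.

- The target 14 is a 1,4-benzodioxane neolignan. Ring C carries ring A on C2 and a methyl group on C3; ring B carries a methoxy group on C5 and an (E)-3-hydroxyprop-1-enyl chain on C7.
- C2 and C3 are the only stereocentres. Both are R, and ring A and the methyl group are trans. Nothing else in the molecule can relay chirality, so the absolute configuration must come from a catalyst or the chiral pool.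
- The two ring oxygens are constitutionally different. O4 (next to the C5 methoxy group, para to C7) carries C3, and O1 carries C2. The two parent phenolic oxygens are similar in reactivity, so this assignment is a real regiochemical problem.
- Sensitive groups: the C2–O1 bond is a benzylic ether on electron-rich ring A and can ionise under acid, which would epimerise C2. The cinnamyl alcohol is prone to ionisation, oxidation and alkene migration. Both arenes are oxidisable.
- The classical bond formations take place at the stereocentres themselves: at C2 a benzylic carbon prone to SN1, and at C3 a secondary carbon attacked by a hindered phenol.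
- The feature exploited here: C3 is a secondary carbon bearing O4, H, C2 and a methyl group. That is exactly the pattern left when an O–H adds in the Markovnikov sense across a terminal vinyl group. Read this way, C2 (bearing O1, ring A, H and a vinyl group) is the carbinol carbon of a branched 1-arylallyl aryl ether, the product type of iridium-catalysed asymmetric allylic etherification.

## Retrosynthetic reasoning

**14 ⇒ 12 + 13 (C7–alkenyl bond).** The cinnamyl alcohol is the most fragile group and would itself react in the ring closure (a styrene-type alkene accepts hydrogen atoms). It is therefore attached last, by Suzuki–Miyaura coupling of aryl bromide 12 with the alkenyl boronate 13. Until then ring B carries only an inert bromine at C7.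

**12 ⇒ 10 (O4–C3 bond and the C-methyl group, via radical 11).** Ring C is opened at O4–C3 and one hydrogen is removed from the methyl group, which gives the vinyl group of phenol 10. This cut removes the ring, the methyl group and the C3 stereocentre in one move and leaves a precursor with a single stereocentre. The forward reaction must add O4–H across the vinyl group with Markovnikov regiochemistry, close the six-membered ring, place the methyl group trans to ring A, and leave the ionisable C2–O1 bond alone. A cobalt-hydride hydrogen-atom-transfer cyclisation under near-neutral conditions is chosen for this.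

**10 ⇒ 9 (unmasking of O4).** O4 must be blocked while O1 is allylated and must be freed without acid, hydrogen or zerovalent palladium, all of which would attack the allylic benzylic ether or the vinyl group. A SEM acetal, removed by fluoride, meets this and cannot migrate to the neighbouring phenoxide.

**9 ⇒ 8 + 7 (O1–C2 bond).** This is the only bond that joins the two halves and the only one formed with catalyst control. The lithium phenoxide 8 (from phenol 4) attacks the allyl carbonate 7 at its aryl-substituted terminus under iridium–phosphoramidite catalysis. Two achiral fragments give the branched ether 9, with C2 set.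

**4 ⇒ 3 ⇒ 2 ⇒ 1 (C8a–O1 bond).** O1 is introduced by Baeyer–Villiger oxidation of an aldehyde. In commercial 1 the free hydroxyl is the future O4 (next to the methoxy group, para to bromine) and the formyl carbon marks the site of O1. The O1/O4 regiochemistry is thus fixed by the starting material and not by a selective reaction.

**7 ⇒ 6 ⇒ 5.** The carbonate comes from the cinnamyl alcohol 6, which comes from the commercial cinnamate 5 by 1,2-reduction.

## Alternatives that were turned down

**Alternative 1:** the textbook route.
- Disconnection: O4–C3 and O1–C2 made one after the other by substitution at the two carbinol carbons of a dihydroxylated propenylarene.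
- Forward key step: Sharpless asymmetric dihydroxylation of (E)-1,2,3-trimethoxy-5-(prop-1-en-1-yl)benzene A1 with AD-mix-α to the (1S,2S)-diol A2. After differentiation of the hydroxyls, a Mitsunobu etherification at the C3 carbinol with phenol 1 (inversion), unmasking of O1, and a second invertive closure at C2.
- Reason for rejection: both stereocentres created by the dihydroxylation then become substitution sites. The first substitution uses a phenol with two ortho substituents on a secondary carbinol next to a protected benzylic oxygen, so it is slow and elimination competes. The second is at a benzylic carbinol on electron-rich ring A, where ionisation competes with SN2 and erodes C2. A1 must be made first, and hydroxyl differentiation brings the count to about ten steps.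

**Alternative 2:** the cycloaddition route.
- Disconnection: both C–O bonds and ring C at once.
- Forward key step: inverse-demand hetero-Diels–Alder reaction of o-quinone A3 (O=C–C=O as heterodiene) with A1, the E geometry translating into the trans ring.
- Reason for rejection: three selectivities are left uncontrolled in one step.
  - Regiochemistry: the nucleophilic, methyl-bearing alkene carbon should bond to the quinone oxygen whose partner carbonyl is the better acceptor. The methoxy group deactivates the remote carbonyl as a vinylogous ester, so the simple polarity argument predicts the constitutional isomer with O1 on the methyl-bearing carbon.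
  - Chemoselectivity: the carbon diene of A3 competes as a carbodiene, and o-quinones dimerise.
  - Enantioselectivity: there is no catalyst control for o-quinone/propenylarene cycloadditions, so 12 would at best be racemic and mixed.

**Alternative 3:** the C2–ring A route.
- Disconnection: the C2–ring A carbon–carbon bond.
- Forward key step: nickel/photoredox decarboxylative arylation of acid A4 with aryl bromide A5. The α-oxygenated C2 radical would be arylated anti to the C3 methyl group.
- Reason for rejection: A4 already contains ring C, the O1/O4 regiochemistry and the C3 stereocentre. Its enantioselective synthesis needs its own asymmetric step and about as many operations as 12 itself, so the precursor is hardly simpler than the product. Control at C2 would rest only on a neighbouring methyl group.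

Key step: step 7

Assumption: the phosphoramidite enantiomer named in step 5 is taken, by analogy with cinnamyl carbonates and phenoxides, to deliver the (S)-ether 9; if the sense of induction is reversed on this substrate, the mirror-image ligand is used and nothing else changes.

## Route

Step 1
Reactants: 1 5-bromo-2-hydroxy-3-methoxybenzaldehyde
Product: 2 5-bromo-3-methoxy-2-{[2-(trimethylsilyl)ethoxy]methoxy}benzaldehyde
Conditions: SEMCl, iPr2NEt, CH2Cl2, 0 °C to rt
Reagents that add atoms: 2-(trimethylsilyl)ethoxymethyl chloride (SEMCl), C[Si](C)(C)CCOCCl
Why: O-alkylation of the phenol by the chloromethyl ether; the hydroxyl of 1 is the future O4, and the acetal formed cannot migrate to a neighbouring phenoxide in step 5 and is later cleaved by fluoride alone.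

Step 2
Reactants: 2 5-bromo-3-methoxy-2-{[2-(trimethylsilyl)ethoxy]methoxy}benzaldehyde
Product: 4 5-bromo-3-methoxy-2-{[2-(trimethylsilyl)ethoxy]methoxy}phenol, via aryl formate 3 (not isolated)
Conditions: mCPBA, CH2Cl2, 0 °C to rt; aqueous NaHCO3/Na2S2O3 wash; then K2CO3 (cat.), MeOH, rt
Reagents that add atoms: 3-chloroperoxybenzoic acid (mCPBA), OOC(=O)c1cccc(Cl)c1
Why: Baeyer–Villiger (Dakin-type) oxidation; the electron-rich ortho-alkoxy aryl group migrates in the Criegee intermediate to give formate 3, and methanolysis frees the phenol, so the former formyl carbon fixes the position of O1 without any selective step.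

Step 3
Reactants: 5 methyl (E)-3-(3,4,5-trimethoxyphenyl)prop-2-enoate
Product: 6 (E)-3-(3,4,5-trimethoxyphenyl)prop-2-en-1-ol
Conditions: iBu2AlH (2.2 equiv), CH2Cl2, −78 °C to 0 °C; aqueous potassium sodium tartrate
Reagents that add atoms: none
Why: 1,2-reduction of the conjugated ester by the aluminium hydride; the alkene and its E geometry are not touched.

Step 4
Reactants: 6 (E)-3-(3,4,5-trimethoxyphenyl)prop-2-en-1-ol
Product: 7 methyl (E)-3-(3,4,5-trimethoxyphenyl)prop-2-en-1-yl carbonate
Conditions: ClCO2Me, pyridine, CH2Cl2, 0 °C
Reagents that add atoms: methyl chloroformate, COC(=O)Cl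
Why: acylation of the primary allylic alcohol; the carbonate is the leaving group for the allylic substitution.

Step 5
Reactants: 4 5-bromo-3-methoxy-2-{[2-(trimethylsilyl)ethoxy]methoxy}phenol; 7 methyl (E)-3-(3,4,5-trimethoxyphenyl)prop-2-en-1-yl carbonate
Product: 9 (S)-5-bromo-1-methoxy-3-{[1-(3,4,5-trimethoxyphenyl)prop-2-en-1-yl]oxy}-2-{[2-(trimethylsilyl)ethoxy]methoxy}benzene, via lithium phenoxide 8 (not isolated)
Conditions: 4 (1.3 equiv), LiN(SiMe3)2 (1.3 equiv), THF, 0 °C; then 7, [Ir(cod)Cl]2 (2 mol %), (Sa,Sc,Sc)-O,O'-(1,1'-binaphthalene-2,2'-diyl) N,N-bis(1-phenylethyl)phosphoramidite (4 mol %), THF, 50 °C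
Reagents that add atoms: none
Why: iridium-catalysed asymmetric allylic etherification; the cyclometalated iridium–phosphoramidite ionises 7 to an allyl complex that the phenoxide attacks at the aryl-substituted terminus (branched product), and the ligand fixes the face, setting C2. The centre is (S) in 9 and becomes (R) in ring C only because the vinyl carbon outranks ring A once it carries O4; only O1 can react because O4 is blocked.

Step 6
Reactants: 9 (S)-5-bromo-1-methoxy-3-{[1-(3,4,5-trimethoxyphenyl)prop-2-en-1-yl]oxy}-2-{[2-(trimethylsilyl)ethoxy]methoxy}benzene
Product: 10 (S)-4-bromo-2-methoxy-6-{[1-(3,4,5-trimethoxyphenyl)prop-2-en-1-yl]oxy}phenol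
Conditions: Bu4NF (3 equiv), THF, 60 °C; pH 7 buffer work-up
Reagents that add atoms: none
Why: fluoride attacks silicon and the acetal fragments to ethene, formaldehyde and the phenoxide (O4); no acid, hydrogen or palladium is present, so the allylic benzylic ether, the vinyl group and the C2 centre are untouched.

Step 7
Reactants: 10 (S)-4-bromo-2-methoxy-6-{[1-(3,4,5-trimethoxyphenyl)prop-2-en-1-yl]oxy}phenol
Product: 12 (2R,3R)-7-bromo-5-methoxy-3-methyl-2-(3,4,5-trimethoxyphenyl)-2,3-dihydro-1,4-benzodioxine, via C3 radical 11 (not isolated)
Conditions: Co(salen) [trans-N,N'-bis(3,5-di-tert-butylsalicylidene)-1,2-cyclohexanediaminatocobalt, C36H52CoN2O2, divalent cobalt] (5 mol %, the enantiomer matched to the substrate), N-fluoro-2,4,6-trimethylpyridinium tetrafluoroborate (1.3 equiv), (Me2SiH)2O (1.3 equiv), PhCF3 (0.05 M), 0 °C to rt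
Reagents that add atoms: none
Why: The cobalt hydride generated from the N-fluoro oxidant and the silane transfers a hydrogen atom to the unsubstituted terminus of the vinyl group (Mukaiyama-type, Markovnikov), giving the secondary C3 radical 11, which is captured by cobalt and oxidised to a cationic tetravalent alkylcobalt species. The free O4–H then displaces cobalt at C3 with inversion in a 6-exo-trig closure of ring C (C3 inside the ring, the former CH2 outside as the methyl group), and 2,4,6-trimethylpyridine takes up the proton. The closest known reaction type is the cobalt-salen/N-fluoropyridinium/silane radical–polar crossover hydroalkoxylation of unactivated terminal alkenes by tethered hydroxyl groups to five- and six-membered cyclic ethers. The new stereocentre C3 is controlled by C2: the two diastereomeric alkylcobalt species interconvert through 11 by cobalt–carbon homolysis, and the closure that places ring A on C2 and the methyl group on C3 both pseudo-equatorial on the forming half-chair (trans) should be the faster one under Curtin–Hammett conditions. The enantiopure salen ligand is a second, tunable control element, and the matched complex is chosen by trial. No bond to C2 is made or broken, so the enantiomeric purity from step 5 is carried over unchanged. Regioselectivity is secured by hydrogen-atom transfer to the terminal carbon, chemoselectivity by the vinyl group being the only alkene and by the inertness of the aryl bromide, and the benzylic C2–O1 bond is safe because the only acid present is the pyridinium salt. In one operation the step closes ring C, forms O4–C3, creates the C-methyl group and sets the second stereocentre.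

Step 8
Reactants: 12 (2R,3R)-7-bromo-5-methoxy-3-methyl-2-(3,4,5-trimethoxyphenyl)-2,3-dihydro-1,4-benzodioxine; 13 (E)-3-(4,4,5,5-tetramethyl-1,3,2-dioxaborolan-2-yl)prop-2-en-1-ol
Product: 14 (E)-3-[(2R,3R)-5-methoxy-3-methyl-2-(3,4,5-trimethoxyphenyl)-2,3-dihydro-1,4-benzodioxin-7-yl]prop-2-en-1-ol
Conditions: Pd(dppf)Cl2 (5 mol %), K2CO3 (3 equiv), 1,4-dioxane/H2O (4:1), 80 °C
Reagents that add atoms: none
Why: Suzuki–Miyaura coupling; zerovalent palladium inserts into C7–Br, the alkenyl group is transferred with retention of its E geometry, and reductive elimination forms the C7–alkenyl bond. The mildly basic conditions touch neither stereocentre nor the benzylic ether.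

## Compound list

1 | 5-bromo-2-hydroxy-3-methoxybenzaldehyde | O=Cc1cc(Br)cc(OC)c1O | starting material
2 | 5-bromo-3-methoxy-2-{[2-(trimethylsilyl)ethoxy]methoxy}benzaldehyde | O=Cc1cc(Br)cc(OC)c1OCOCC[Si](C)(C)C | intermediate
3 | 5-bromo-3-methoxy-2-{[2-(trimethylsilyl)ethoxy]methoxy}phenyl formate | O=COc1cc(Br)cc(OC)c1OCOCC[Si](C)(C)C | intermediate (not isolated)
4 | 5-bromo-3-methoxy-2-{[2-(trimethylsilyl)ethoxy]methoxy}phenol | Oc1cc(Br)cc(OC)c1OCOCC[Si](C)(C)C | intermediate
5 | methyl (E)-3-(3,4,5-trimethoxyphenyl)prop-2-enoate | COC(=O)/C=C/c1cc(OC)c(OC)c(OC)c1 | starting material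
6 | (E)-3-(3,4,5-trimethoxyphenyl)prop-2-en-1-ol | OC/C=C/c1cc(OC)c(OC)c(OC)c1 | intermediate
7 | methyl (E)-3-(3,4,5-trimethoxyphenyl)prop-2-en-1-yl carbonate | COC(=O)OC/C=C/c1cc(OC)c(OC)c(OC)c1 | intermediate
8 | lithium 5-bromo-3-methoxy-2-{[2-(trimethylsilyl)ethoxy]methoxy}phenolate | [Li+].[O-]c1cc(Br)cc(OC)c1OCOCC[Si](C)(C)C | intermediate (not isolated)
9 | (S)-5-bromo-1-methoxy-3-{[1-(3,4,5-trimethoxyphenyl)prop-2-en-1-yl]oxy}-2-{[2-(trimethylsilyl)ethoxy]methoxy}benzene | COc1cc([C@H](C=C)Oc2cc(Br)cc(OC)c2OCOCC[Si](C)(C)C)cc(OC)c1OC | intermediate
10 | (S)-4-bromo-2-methoxy-6-{[1-(3,4,5-trimethoxyphenyl)prop-2-en-1-yl]oxy}phenol | COc1cc([C@H](C=C)Oc2cc(Br)cc(OC)c2O)cc(OC)c1OC | intermediate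
11 | (1S)-1-(5-bromo-2-hydroxy-3-methoxyphenoxy)-1-(3,4,5-trimethoxyphenyl)propan-2-yl radical | COc1cc([C@H]([CH]C)Oc2cc(Br)cc(OC)c2O)cc(OC)c1OC | intermediate (not isolated)
12 | (2R,3R)-7-bromo-5-methoxy-3-methyl-2-(3,4,5-trimethoxyphenyl)-2,3-dihydro-1,4-benzodioxine | COc1cc([C@H]2Oc3cc(Br)cc(OC)c3O[C@@H]2C)cc(OC)c1OC | intermediate
13 | (E)-3-(4,4,5,5-tetramethyl-1,3,2-dioxaborolan-2-yl)prop-2-en-1-ol | OC/C=C/B1OC(C)(C)C(C)(C)O1 | starting material
14 | (E)-3-[(2R,3R)-5-methoxy-3-methyl-2-(3,4,5-trimethoxyphenyl)-2,3-dihydro-1,4-benzodioxin-7-yl]prop-2-en-1-ol | COc1cc([C@H]2Oc3cc(/C=C/CO)cc(OC)c3O[C@@H]2C)cc(OC)c1OC | target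

## Step count and least certain steps

Total step count: 8. Longest linear sequence: 6 steps (steps 1, 2, 5, 6, 7, 8 from 1; equally steps 3, 4, 5, 6, 7, 8 from 5).

**Step 7 (key step).** Two processes are most likely to go wrong.
- The C3 radical may fragment before cobalt captures it, by β-scission of the benzylic C2–O1 bond with loss of the aryloxyl group. That bond is weak and the alkene formed would be conjugated with ring A.
- The ring closure is under kinetic control, and the preference for the trans arrangement is modest, so facial discrimination at C3 may be insufficient.

Fallback: a polar, two-step closure that never places a radical on C3. It sets out from 10. Iodine and NaHCO3 in MeCN at 0 °C effect an iodoetherification (anti addition, O4 attacking the internal carbon in a 6-exo closure) to (2R,3S)-7-bromo-3-(iodomethyl)-5-methoxy-2-(3,4,5-trimethoxyphenyl)-2,3-dihydro-1,4-benzodioxine F1. Radical deiodination with Bu3SnH and catalytic AIBN in toluene at 80 °C then replaces iodine by hydrogen; the primary radical is quenched by the tin hydride faster than it fragments, and the aryl bromide reacts far more slowly than the alkyl iodide. The sequence returns to the route at 12 at the cost of one step.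

**Step 5.** Erosion of enantiomeric purity or of the branched/linear ratio is the main concern, because the product is an ionisable allylic benzylic aryl ether that the catalyst can re-ionise. The ortho-substituted phenoxide may also attack the allyl complex slowly.

Fallback: a stereospecific substitution in place of catalyst control. It sets out from 4. Commercial 3,4,5-trimethoxybenzaldehyde is vinylated enantioselectively (divinylzinc, catalytic chiral β-amino alcohol, toluene, 0 °C) to (R)-1-(3,4,5-trimethoxyphenyl)prop-2-en-1-ol F2. A Mitsunobu reaction of F2 with 4 (PPh3, diisopropyl azodicarboxylate, toluene, −20 °C) forms O1–C2 with inversion and returns to the route at 9.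

**Step 6.** Cleavage of the aryl SEM ether may be slow, and the hot basic fluoride may shift the doubly activated C2–H (allylic, benzylic, α to oxygen) to give an enol ether.

Fallback: omit the separate deprotection. It sets out from 9, which is submitted directly to the conditions of step 7. The acetal-protected O4 attacks the alkylcobalt centre, and the resulting oxonium ion sheds the alkoxymethyl group. Such deprotective cyclisations are established for acetal- and silyl-protected aliphatic alcohols and are extended here to an aryl acetal. The fallback returns to the route at 12 and makes no new compound.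

**Step 8.** Palladium hydride formed during the coupling may isomerise the allylic alcohol to an aldehyde, and the alkenyl boronate may protodeboronate while oxidative addition into the electron-rich aryl bromide is slow.

Fallback: build the side chain in two steps from an acrylate. It sets out from 12. A Heck reaction with methyl acrylate (Pd(OAc)2, tri(o-tolyl)phosphine, Et3N, DMF, 100 °C) gives methyl (E)-3-[(2R,3R)-5-methoxy-3-methyl-2-(3,4,5-trimethoxyphenyl)-2,3-dihydro-1,4-benzodioxin-7-yl]prop-2-enoate F3. Reduction of F3 with iBu2AlH in CH2Cl2 at −78 °C returns to the route at 14.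

## Further compounds

F1 | step 7 | (2R,3S)-7-bromo-3-(iodomethyl)-5-methoxy-2-(3,4,5-trimethoxyphenyl)-2,3-dihydro-1,4-benzodioxine | COc1cc([C@H]2Oc3cc(Br)cc(OC)c3O[C@@H]2CI)cc(OC)c1OC
F2 | step 5 | (R)-1-(3,4,5-trimethoxyphenyl)prop-2-en-1-ol | COc1cc([C@@H](C=C)O)cc(OC)c1OC
F0 | step 6 | none | none
F3 | step 8 | methyl (E)-3-[(2R,3R)-5-methoxy-3-methyl-2-(3,4,5-trimethoxyphenyl)-2,3-dihydro-1,4-benzodioxin-7-yl]prop-2-enoate | COc1cc([C@H]2Oc3cc(/C=C/C(=O)OC)cc(OC)c3O[C@@H]2C)cc(OC)c1OC
A1 | alternative 1 | (E)-1,2,3-trimethoxy-5-(prop-1-en-1-yl)benzene | C/C=C/c1cc(OC)c(OC)c(OC)c1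
A2 | alternative 1 | (1S,2S)-1-(3,4,5-trimethoxyphenyl)propane-1,2-diol | C[C@H](O)[C@@H](O)c1cc(OC)c(OC)c(OC)c1
A3 | alternative 2 | 5-bromo-3-methoxycyclohexa-3,5-diene-1,2-dione | COC1=CC(Br)=CC(=O)C1=O
A4 | alternative 3 | (3R)-7-bromo-5-methoxy-3-methyl-2,3-dihydro-1,4-benzodioxine-2-carboxylic acid | COc1cc(Br)cc2OC(C(=O)O)[C@@H](C)Oc12
A5 | alternative 3 | 5-bromo-1,2,3-trimethoxybenzene | COc1cc(Br)cc(OC)c1OC
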